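**Total synthesis plan for CNP0320659.1 (30): ring A by ketene–ynol ether benzannulation**

TIPS = triisopropylsilyl, TBS = tert-butyldimethylsilyl. Isoflavan numbering (O1, C2, C3, C4, C4a, C5–C8, C8a; ring B primed) is used for the target and for the atoms that become part of it.

## The problem

Compound 30 is a (3R)-isoflavan: a chroman (rings A and C) whose C3 carries a 5-hydroxy-2,2-dimethyl-2H-chromen-8-yl group (ring B with its fused pyran). Ring A is a 1,3,5-trioxygenated benzene in which all three oxygens differ: O1 is the ring ether, O5 a methyl ether and O7 a free phenol. A route from a symmetrical triol would therefore have to tell three nearly equivalent positions apart and place the only carbon substituent (C4 on C4a) between two of them.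

C3 is the sole stereocentre, a tertiary benzylic carbon with no neighbouring carbonyl or heteroatom in the target. No other element can relay chirality to it, so it must be set by a catalyst. It is best set where it is not alpha to a carbonyl, so that it cannot epimerise later.

The 2,2-dimethylchromene is the fragile part. Its styrene-type double bond rules out hydrogenolysis, and the strong Brønsted or Lewis acids normally used to cleave aryl methyl or benzyl ethers add to it or open the pyran. Protecting groups must therefore leave with fluoride or zerovalent palladium.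

The feature that makes the key step possible is on ring A: C4a bears the single carbon substituent, flanked by oxygenated C5 and C8a, with O7 para. That is the pattern produced when a vinylketene carrying a 3-alkoxy group combines with an ynol ether, and the three oxygens arrive in three different states (free hydroxyl, silyl ether, alkyl ether).

## Retrosynthesis

**Endgame, 30 back to 28.** The last cuts are the O7–allyl bond (30 from allyl ether 29) and the O1–C2 bond (29 from phenol–alcohol 28). Closing ring C at O1–C2 is preferred to an aryl C–O coupling at C8a or a C4–C4a alkylation, because the ring-A synthesis delivers C8a already oxygenated and C4 already attached. What is left is an intramolecular etherification at a primary, non-stereogenic carbon. The forward reaction must tolerate the free ring-B phenol, which is para to the side chain and cannot cyclise.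

**Differentiation of the ring-A oxygens, 28 back to 26.** Triol 28 comes from the fully silylated methyl ether 27 by fluoride, and 27 from phenol 26 by O-methylation. In 26 the three ring-A oxygens are already distinct: free OH at C5, TIPS ether at C8a, allyl ether at C7. No selective protection of a symmetrical arene is needed; only a methylation and a global desilylation are asked for.

**Key disconnection, 26 to 19 and 21.** Ring A is taken apart at C4a–C5 and C8–C8a (the C5–C6 bond is broken and re-formed in the course of the step). This gives siloxyalkyne 19, which holds the whole C2–C3–C4 chain, the stereocentre and ring B, and the four-carbon cyclobutenone 21. Compared with joining a preformed, differentially protected ring A to C4, this cut removes every regiochemical question on ring A, because the positions of the oxygens follow from the polarity of the cycloaddition. The forward reaction must be thermal and neutral and must engage only the ynol ether among four π-systems.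

**Ynol ether, 19 back to 16.** The O–C≡C unit is traced to the ester group of 16 by a one-carbon homologation of the Kowalski type that is stopped at the ynolate 18 and silylated on oxygen. The ester carbonyl carbon becomes C8a and the inserted carbon becomes C4a. This is preferred to building a terminal alkyne and oxidising it, which costs more steps. The precursor 16 is a plain β-aryl ester. The forward reaction requires strong base, which the β-stereocentre (not enolisable) tolerates.

**Open-chain ester, 16 back to 12.** Ester 16 (through acid 15) is the ring-opened, O-silylated form of γ-lactone 12. The lactone is the more natural retron because a butenolide is a rigid acceptor for asymmetric conjugate addition. The price is a hydrolysis and silylation sequence that traps the hydroxy acid before it recloses.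

**Stereocentre, 12 to 10 and 11.** The C3–C1' bond is cut to give boronic acid 10 and furan-2(5H)-one 11. A rhodium-catalysed conjugate addition forms this bond and the stereocentre in one catalytic step, at a carbon beta to the carbonyl. Setting it by alkylation of an arylacetic acid derivative would place it alpha to a carbonyl and require an auxiliary. The forward reaction has to outrun protodeboronation of an ortho-alkoxy boronic acid.

**Ring B, 10 back to 1 and 3.** Boronic acid 10 comes from bromide 7 by halogen–metal exchange. The pyran ring of 7 is opened at O–C(Me2) and at the aryl–C4 bond to give propargyl ether 4, made from mono-silylated bromoresorcinol 2 and chloride 3; 2 comes from 4-bromoresorcinol 1. The bromine serves twice: it blocks one ortho position, so the Claisen rearrangement can only go to the carbon between the two oxygens, and it later becomes the boron handle.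

**Cyclobutenone, 21 back to 20.** The allyl enol ether 21 is derived from commercial 3-ethoxycyclobut-2-en-1-one 20 by alkoxy exchange. Allyl is chosen because it is the one phenol protecting group that survives fluoride and base and is removed under neutral conditions compatible with the chromene.

## Roads not taken

**Alternative 1:** Cut C3–C4 and the O1–C2 acyl bond. In the forward sense, the ortho-quinone methide released by base from sulfone A1 (3-methoxy-2-[(phenylsulfonyl)methyl]-5-(triisopropylsilyloxy)phenol) is trapped by the chiral ammonium enolate formed from arylacetic acid A2 (the ring-B acetic acid) and an isothiourea catalyst. The product is the (3R)-3-arylchroman-2-one A3.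

- Merits: ring C and the stereocentre are formed in one catalytic, convergent step from two aromatic fragments, and the route would be several steps shorter than the chosen one.
- Weak points for this target:
  - The methide carbon of the quinone methide from A1 is unsubstituted. Such parent quinone methides oligomerise readily, and the annulation is best established for substituted ones.
  - The stereocentre of A3 is alpha to an aryl ester and carries an aryl group, so it is easily enolised by the base that generates the quinone methide.
  - A1 requires C-functionalisation of an unsymmetrical diether specifically at the position between OH and OMe.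
  - The lactone must afterwards be reduced and ring C closed a second time.
- Comparison: in step count and convergence this road is better. The chosen plan sets against it a stereocentre (in 12) that is never alpha to a carbonyl, and a ring-A oxygen pattern fixed by mechanism instead of by selective aromatic substitution.

**Alternative 2:** Cut O1–C8a and C4–C4a. The aryne generated from ortho-silylaryl triflate A4 is attacked at C8a by the alkoxide of chloro alcohol A5 ((2R)-3-chloro-2-arylpropan-1-ol), and the resulting aryl anion at C4a displaces chloride (6-exo-tet) to give the bis-silylated isoflavan A6.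

- Merits: the complete isoflavan skeleton appears in one operation with the stereocentre imported untouched, and only a desilylation would remain. If the annulation worked, this would be the shortest endgame of all.
- Weak points for this target:
  - The γ-chloro alkoxide of A5 can close to an oxetane before it meets the aryne.
  - The aryl anion can be protonated by the alcohol before it alkylates, leaving an open aryl ether with no way to form C4–C4a.
  - Trapping an aryne-derived anion with an unactivated primary chloride is less secure than trapping with carbonyl electrophiles.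
  - A4 and A5 each need a multistep, regio- or enantioselective preparation of their own.
- Comparison: this road wins on brevity after the fragments are in hand and needs no Mitsunobu closure or allyl group. The chosen plan offers a key step whose regiochemistry is pericyclic and independent of competing anion chemistry, and its chiral fragment (12) comes from a catalytic asymmetric reaction on commercial 11.

**Alternative 3:** Cut C3–C1' and C4–C4a. The boronate complex from vinylboronic ester A8 and aryllithium 8 couples with ring-A triflate A7 under a palladium catalyst bearing a chiral ferrocenyl bisphosphine. Palladium-induced 1,2-migration of the ring-B aryl from boron to C3 accompanies C4–C4a bond formation and gives the secondary boronate A9.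

- Merits: three simple components, catalytic enantiocontrol, and use of the same bromide 7 as the chosen route. The linear sequence would probably be shorter.
- Weak points for this target:
  - A7 is a very electron-rich aryl triflate flanked by two ortho alkoxy groups, which is unfavourable for oxidative addition and hindered at the coupling stage.
  - The migrating aryl group is ortho-substituted.
  - A9 lacks C2, so a one-carbon homologation of a hindered benzylic boronate, an oxidation, an acidic removal of the methoxymethyl group in the presence of the chromene and a ring closure must follow.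
- Comparison: enantiocontrol is comparable to the rhodium step of the chosen plan and convergence is higher. The chosen plan avoids the hindered cross-coupling and any acidic deprotection, and it does not need a regioselectively tri-differentiated ring-A fragment.

Key step: step 10

Assumption: the sense of induction of [Rh(OH)((R)-BINAP)]2 with butenolide 11 is taken to follow that known for five- and six-membered cyclic enones, which predicts (R)-12. If the opposite sense is found, (S)-BINAP is used and nothing else changes.

## Route

Step 1
Reactants: 1 4-bromoresorcinol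
Product: 2 2-bromo-5-(triisopropylsilyloxy)phenol
Conditions: TIPSCl (1.05 equiv), imidazole, CH2Cl2, 0 °C → rt
Reagents that add atoms: chlorotriisopropylsilane, CC(C)[Si](Cl)(C(C)C)C(C)C
Why: Silylation with a bulky chlorosilane under imidazole catalysis is sterically governed; the hydroxyl para to bromine is open while the one ortho to bromine is shielded and hydrogen-bonded to the halogen, so the 5-silyl ether should predominate and be separable from regioisomer and bis-ether.

Step 2
Reactants: 2 2-bromo-5-(triisopropylsilyloxy)phenol; 3 3-chloro-3-methylbut-1-yne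
Product: 4 [4-bromo-3-(2-methylbut-3-yn-2-yloxy)phenoxy]triisopropylsilane
Conditions: CuCl2·2H2O (cat.), DBU, MeCN, 0 °C
Reagents that add atoms: none
Why: Copper-catalysed propargylic substitution of a tertiary propargylic chloride by a phenol is the standard entry to aryl 1,1-dimethylpropargyl ethers and tolerates ortho-halogen and aryl silyl ethers.

Step 3
Reactants: 4 [4-bromo-3-(2-methylbut-3-yn-2-yloxy)phenoxy]triisopropylsilane
Product: 7 8-bromo-2,2-dimethyl-5-(triisopropylsilyloxy)-2H-chromene, via allenylphenol 5 (not isolated), via ortho-quinone methide 6 (not isolated)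
Conditions: N,N-diethylaniline, 170 °C
Reagents that add atoms: none
Why: Aromatic propargyl Claisen rearrangement can only end at the ortho carbon that bears hydrogen (the other is blocked by bromine), giving 5; a 1,5-hydrogen shift to 6 and oxa-6π electrocyclisation then close the pyran, the geminal methyl groups accelerating the cascade.

Step 4
Reactants: 7 8-bromo-2,2-dimethyl-5-(triisopropylsilyloxy)-2H-chromene
Product: 10 [2,2-dimethyl-5-(triisopropylsilyloxy)-2H-chromen-8-yl]boronic acid, via aryllithium 8 (not isolated), via lithium triisopropoxyborate 9 (not isolated)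
Conditions: n-BuLi, THF, −78 °C; B(OiPr)3, −78 °C → rt; 1 M HCl to pH 5, 0 °C
Reagents that add atoms: triisopropyl borate, CC(C)OB(OC(C)C)OC(C)C; water, O
Why: Bromine–lithium exchange next to the ring oxygen is fast at −78 °C and leaves the para silyl ether alone; borylation of 8 gives ate complex 9, hydrolysed on mild acidic work-up.

Step 5
Reactants: 10 [2,2-dimethyl-5-(triisopropylsilyloxy)-2H-chromen-8-yl]boronic acid; 11 furan-2(5H)-one
Product: 12 (4R)-4-[2,2-dimethyl-5-(triisopropylsilyloxy)-2H-chromen-8-yl]oxolan-2-one
Conditions: [Rh(OH)((R)-BINAP)]2 (3 mol% Rh), 11 (2.5 equiv), 1,4-dioxane/H2O 10:1, 40 °C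
Reagents that add atoms: none
Why: Hayashi–Miyaura asymmetric conjugate addition: transmetalation to the hydroxo complex of monovalent rhodium, enantioface-selective insertion of the s-trans-locked butenolide into the aryl–rhodium bond under control of the (R)-bisphosphine, and hydrolysis of the rhodium enolate set the future C3 as R; base-free, low-temperature conditions limit protodeboronation and spare the aryl silyl ether.

Step 6
Reactants: 12 (4R)-4-[2,2-dimethyl-5-(triisopropylsilyloxy)-2H-chromen-8-yl]oxolan-2-one
Product: 15 (3R)-4-(tert-butyldimethylsilyloxy)-3-[2,2-dimethyl-5-(triisopropylsilyloxy)-2H-chromen-8-yl]butanoic acid, via lithium hydroxy carboxylate 13 (not isolated), via bis-silyl derivative 14 (not isolated)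
Conditions: LiOH·H2O, THF/H2O, 0 °C → rt, evaporate; TBSCl, imidazole, DMF, rt; K2CO3, MeOH/THF/H2O, 0 °C; work-up at pH 5 (NaH2PO4 buffer)
Reagents that add atoms: lithium hydroxide, [Li+].[OH-]; tert-butylchlorodimethylsilane, CC(C)(C)[Si](C)(C)Cl
Why: Saponification, exhaustive silylation and selective hydrolysis of the labile silyl ester is the standard way to hold a γ-hydroxy acid open; the stereocentre is beta to the carboxyl group and cannot enolise.

Step 7
Reactants: 15 (3R)-4-(tert-butyldimethylsilyloxy)-3-[2,2-dimethyl-5-(triisopropylsilyloxy)-2H-chromen-8-yl]butanoic acid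
Product: 16 methyl (3R)-4-(tert-butyldimethylsilyloxy)-3-[2,2-dimethyl-5-(triisopropylsilyloxy)-2H-chromen-8-yl]butanoate
Conditions: Me3SiCHN2, toluene/MeOH 4:1, 0 °C
Reagents that add atoms: (trimethylsilyl)diazomethane, C[Si](C)(C)C=[N+]=[N-]
Why: Diazoalkane esterification is neutral and fast, so neither silyl ether is cleaved and acid-catalysed relactonisation is avoided.

Step 8
Reactants: 16 methyl (3R)-4-(tert-butyldimethylsilyloxy)-3-[2,2-dimethyl-5-(triisopropylsilyloxy)-2H-chromen-8-yl]butanoate
Product: 19 tert-butyl{[(2R)-2-[2,2-dimethyl-5-(triisopropylsilyloxy)-2H-chromen-8-yl]-5-(triisopropylsilyloxy)pent-4-yn-1-yl]oxy}dimethylsilane, via lithium dibromoenolate 17 (not isolated), via lithium ynolate 18 (not isolated)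
Conditions: CH2Br2, lithium 2,2,6,6-tetramethylpiperidide, THF, −78 °C; LiN(SiMe3)2, −78 °C; n-BuLi, −78 °C → rt; TIPSCl, −78 °C → rt; chromatography on Et3N-deactivated silica
Reagents that add atoms: dibromomethane, BrCBr; chlorotriisopropylsilane, CC(C)[Si](Cl)(C(C)C)C(C)C
Why: Kowalski ester homologation stopped at the ynolate: dibromomethyllithium adds to the ester, base gives enolate 17, bromine–lithium exchange triggers 1,2-migration of the alkyl chain to give 18, and the bulky chlorosilane silylates on oxygen; the stereocentre is beta to the reacting carbonyl and is not touched.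

Step 9
Reactants: 20 3-ethoxycyclobut-2-en-1-one
Product: 21 3-(prop-2-enyloxy)cyclobut-2-en-1-one
Conditions: allyl alcohol (excess), TsOH·H2O (cat.), 40 °C, ethanol removed under reduced pressure
Reagents that add atoms: prop-2-en-1-ol, C=CCO
Why: Acid-catalysed alkoxy exchange of a vinylogous ester (addition of the alcohol to the O-protonated enone, loss of ethanol), driven by excess alcohol and removal of the more volatile ethanol.

Step 10
Reactants: 19 tert-butyl{[(2R)-2-[2,2-dimethyl-5-(triisopropylsilyloxy)-2H-chromen-8-yl]-5-(triisopropylsilyloxy)pent-4-yn-1-yl]oxy}dimethylsilane; 21 3-(prop-2-enyloxy)cyclobut-2-en-1-one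
Product: 26 2-[(2R)-3-(tert-butyldimethylsilyloxy)-2-[2,2-dimethyl-5-(triisopropylsilyloxy)-2H-chromen-8-yl]propyl]-5-(prop-2-enyloxy)-3-(triisopropylsilyloxy)phenol, via vinylketene 22 (not isolated), via vinylcyclobutenone 23 (not isolated), via dienylketene 24 (not isolated), via cyclohexadienone 25 (not isolated)
Conditions: 21 (1.3 equiv), toluene, 80 °C then 110 °C, argon, sealed tube
Reagents that add atoms: none
Why: On heating, 21 undergoes reversible 4π-electrocyclic opening to vinylketene 22. The ketene C=C of 22 adds across the electron-rich triple bond of 19 in a polar [2+2] cycloaddition in which the electrophilic ketene carbonyl carbon bonds to the nucleophilic carbon of the ynol ether remote from oxygen (C4a), giving 23 and forming C4a–C5 and C8–C8a. Cyclobutenone 23 opens (4π) to dienylketene 24, and ring A is closed by thermal disrotatory 6π-electrocyclisation between the ketene carbon (C5) and the terminal methylene (C6) to give 25, which tautomerises irreversibly to phenol 26. The closest known reaction type is the Danheiser benzannulation of cyclobutenones with trialkylsiloxyalkynes, which gives 2-substituted resorcinol monosilyl ethers; a 3-alkoxycyclobutenone extends it to the 1,3,5-trioxygenated pattern. No stereocentre is created, and C3 lies two carbons from the alkyne in a neutral aprotic medium, so its configuration is carried through. The step needs regioselectivity and chemoselectivity: the first is fixed by the polarisation of the ynol ether, which places the side chain between the free hydroxyl and the silyl ether and the allyloxy group para to it; the second rests on 19 being by far the most nucleophilic π-system present, so the chromene and allyl double bonds stay out of the reaction, while at or below 110 °C Claisen rearrangements of the allyl ethers remain slow.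

Step 11
Reactants: 26 2-[(2R)-3-(tert-butyldimethylsilyloxy)-2-[2,2-dimethyl-5-(triisopropylsilyloxy)-2H-chromen-8-yl]propyl]-5-(prop-2-enyloxy)-3-(triisopropylsilyloxy)phenol
Product: 27 tert-butyl{(2R)-2-[2,2-dimethyl-5-(triisopropylsilyloxy)-2H-chromen-8-yl]-3-[2-methoxy-4-(prop-2-enyloxy)-6-(triisopropylsilyloxy)phenyl]propoxy}dimethylsilane
Conditions: MeI, K2CO3, acetone, rt
Reagents that add atoms: iodomethane, CI
Why: Williamson methylation of the only free phenol; carbonate in acetone at room temperature should not cleave aryl TIPS ethers, and the silyl group cannot migrate between the meta-related oxygens.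

Step 12
Reactants: 27 tert-butyl{(2R)-2-[2,2-dimethyl-5-(triisopropylsilyloxy)-2H-chromen-8-yl]-3-[2-methoxy-4-(prop-2-enyloxy)-6-(triisopropylsilyloxy)phenyl]propoxy}dimethylsilane
Product: 28 8-[(2R)-1-hydroxy-3-[2-hydroxy-6-methoxy-4-(prop-2-enyloxy)phenyl]propan-2-yl]-2,2-dimethyl-2H-chromen-5-ol
Conditions: Bu4NF (3.5 equiv), THF, 0 °C → rt, argon
Reagents that add atoms: none
Why: Fluoride-driven desilylation removes both aryl TIPS ethers and the primary TBS ether; allyl and methyl ethers and the chromene are inert to fluoride.

Step 13
Reactants: 28 8-[(2R)-1-hydroxy-3-[2-hydroxy-6-methoxy-4-(prop-2-enyloxy)phenyl]propan-2-yl]-2,2-dimethyl-2H-chromen-5-ol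
Product: 29 8-[(3R)-5-methoxy-7-(prop-2-enyloxy)-3,4-dihydro-2H-chromen-3-yl]-2,2-dimethyl-2H-chromen-5-ol
Conditions: PPh3, diisopropyl azodicarboxylate, THF (0.01 M), 0 °C → rt
Reagents that add atoms: none
Why: Intramolecular Mitsunobu etherification: the primary alcohol is activated as an alkoxyphosphonium ion and the ortho phenoxide closes ring C by 6-exo-tet displacement at the non-stereogenic C2, leaving C3 untouched; the ring-B phenol is para to the chain and cannot cyclise, and high dilution disfavours its intermolecular alkylation.

Step 14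
Reactants: 29 8-[(3R)-5-methoxy-7-(prop-2-enyloxy)-3,4-dihydro-2H-chromen-3-yl]-2,2-dimethyl-2H-chromen-5-ol
Product: 30 8-[(3R)-7-hydroxy-5-methoxy-3,4-dihydro-2H-chromen-3-yl]-2,2-dimethyl-2H-chromen-5-ol (CNP0320659.1)
Conditions: Pd(PPh3)4 (5 mol%), morpholine, THF, rt
Reagents that add atoms: none
Why: Tsuji–Trost-type deallylation: zerovalent palladium ionises the aryl allyl ether to a π-allyl complex and phenoxide, and morpholine traps the allyl group; the neutral conditions leave the chromene, the methyl ether and the stereocentre unchanged.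

## Compound list

1 | 4-bromoresorcinol (4-bromobenzene-1,3-diol) | Oc1ccc(Br)c(O)c1 | starting material
2 | 2-bromo-5-(triisopropylsilyloxy)phenol | Oc1cc(O[Si](C(C)C)(C(C)C)C(C)C)ccc1Br | intermediate
3 | 3-chloro-3-methylbut-1-yne | CC(C)(Cl)C#C | starting material
4 | [4-bromo-3-(2-methylbut-3-yn-2-yloxy)phenoxy]triisopropylsilane | C#CC(C)(C)Oc1cc(O[Si](C(C)C)(C(C)C)C(C)C)ccc1Br | intermediate
5 | 6-bromo-2-(3-methylbuta-1,2-dienyl)-3-(triisopropylsilyloxy)phenol | CC(C)=C=Cc1c(O)c(Br)ccc1O[Si](C(C)C)(C(C)C)C(C)C | intermediate (not isolated)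
6 | 2-bromo-6-(3-methylbut-2-enylidene)-5-(triisopropylsilyloxy)cyclohexa-2,4-dien-1-one | CC(C)=CC=C1C(=O)C(Br)=CC=C1O[Si](C(C)C)(C(C)C)C(C)C | intermediate (not isolated)
7 | 8-bromo-2,2-dimethyl-5-(triisopropylsilyloxy)-2H-chromene | Brc1ccc(O[Si](C(C)C)(C(C)C)C(C)C)c2C=CC(C)(C)Oc12 | intermediate
8 | [2,2-dimethyl-5-(triisopropylsilyloxy)-2H-chromen-8-yl]lithium | [Li]c1ccc(O[Si](C(C)C)(C(C)C)C(C)C)c2C=CC(C)(C)Oc12 | intermediate (not isolated)
9 | lithium [2,2-dimethyl-5-(triisopropylsilyloxy)-2H-chromen-8-yl]triisopropoxyborate | [Li+].CC(C)O[B-](OC(C)C)(OC(C)C)c1ccc(O[Si](C(C)C)(C(C)C)C(C)C)c2C=CC(C)(C)Oc12 | intermediate (not isolated)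
10 | [2,2-dimethyl-5-(triisopropylsilyloxy)-2H-chromen-8-yl]boronic acid | OB(O)c1ccc(O[Si](C(C)C)(C(C)C)C(C)C)c2C=CC(C)(C)Oc12 | intermediate
11 | furan-2(5H)-one | O=C1OCC=C1 | starting material
12 | (4R)-4-[2,2-dimethyl-5-(triisopropylsilyloxy)-2H-chromen-8-yl]oxolan-2-one | O=C1C[C@H](c2ccc(O[Si](C(C)C)(C(C)C)C(C)C)c3C=CC(C)(C)Oc23)CO1 | intermediate
13 | lithium (3R)-3-[2,2-dimethyl-5-(triisopropylsilyloxy)-2H-chromen-8-yl]-4-hydroxybutanoate | [Li+].[O-]C(=O)C[C@H](c1ccc(O[Si](C(C)C)(C(C)C)C(C)C)c2C=CC(C)(C)Oc12)CO | intermediate (not isolated)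
14 | tert-butyldimethylsilyl (3R)-4-(tert-butyldimethylsilyloxy)-3-[2,2-dimethyl-5-(triisopropylsilyloxy)-2H-chromen-8-yl]butanoate | CC(C)(C)[Si](C)(C)OC(=O)C[C@H](c1ccc(O[Si](C(C)C)(C(C)C)C(C)C)c2C=CC(C)(C)Oc12)CO[Si](C)(C)C(C)(C)C | intermediate (not isolated)
15 | (3R)-4-(tert-butyldimethylsilyloxy)-3-[2,2-dimethyl-5-(triisopropylsilyloxy)-2H-chromen-8-yl]butanoic acid | OC(=O)C[C@H](c1ccc(O[Si](C(C)C)(C(C)C)C(C)C)c2C=CC(C)(C)Oc12)CO[Si](C)(C)C(C)(C)C | intermediate
16 | methyl (3R)-4-(tert-butyldimethylsilyloxy)-3-[2,2-dimethyl-5-(triisopropylsilyloxy)-2H-chromen-8-yl]butanoate | COC(=O)C[C@H](c1ccc(O[Si](C(C)C)(C(C)C)C(C)C)c2C=CC(C)(C)Oc12)CO[Si](C)(C)C(C)(C)C | intermediate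
17 | lithium (4R)-1,1-dibromo-5-(tert-butyldimethylsilyloxy)-4-[2,2-dimethyl-5-(triisopropylsilyloxy)-2H-chromen-8-yl]pent-1-en-2-olate | [Li+].[O-]C(=C(Br)Br)C[C@H](c1ccc(O[Si](C(C)C)(C(C)C)C(C)C)c2C=CC(C)(C)Oc12)CO[Si](C)(C)C(C)(C)C | intermediate (not isolated)
18 | lithium (4R)-5-(tert-butyldimethylsilyloxy)-4-[2,2-dimethyl-5-(triisopropylsilyloxy)-2H-chromen-8-yl]pent-1-yn-1-olate | [Li+].[O-]C#CC[C@H](c1ccc(O[Si](C(C)C)(C(C)C)C(C)C)c2C=CC(C)(C)Oc12)CO[Si](C)(C)C(C)(C)C | intermediate (not isolated)
19 | tert-butyl{[(2R)-2-[2,2-dimethyl-5-(triisopropylsilyloxy)-2H-chromen-8-yl]-5-(triisopropylsilyloxy)pent-4-yn-1-yl]oxy}dimethylsilane | CC(C)[Si](C(C)C)(C(C)C)OC#CC[C@H](c1ccc(O[Si](C(C)C)(C(C)C)C(C)C)c2C=CC(C)(C)Oc12)CO[Si](C)(C)C(C)(C)C | intermediate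
20 | 3-ethoxycyclobut-2-en-1-one | CCOC1=CC(=O)C1 | starting material
21 | 3-(prop-2-enyloxy)cyclobut-2-en-1-one | C=CCOC1=CC(=O)C1 | intermediate
22 | 3-(prop-2-enyloxy)buta-1,3-dien-1-one | C=CCOC(=C)C=C=O | intermediate (not isolated)
23 | 2-[(2R)-3-(tert-butyldimethylsilyloxy)-2-[2,2-dimethyl-5-(triisopropylsilyloxy)-2H-chromen-8-yl]propyl]-4-[1-(prop-2-enyloxy)ethenyl]-3-(triisopropylsilyloxy)cyclobut-2-en-1-one (epimers at the ring CH) | O=C1C(C[C@H](c2ccc(O[Si](C(C)C)(C(C)C)C(C)C)c3C=CC(C)(C)Oc23)CO[Si](C)(C)C(C)(C)C)=C(O[Si](C(C)C)(C(C)C)C(C)C)C1C(=C)OCC=C | intermediate (not isolated)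
24 | 2-[(2R)-3-(tert-butyldimethylsilyloxy)-2-[2,2-dimethyl-5-(triisopropylsilyloxy)-2H-chromen-8-yl]propyl]-5-(prop-2-enyloxy)-3-(triisopropylsilyloxy)hexa-1,3,5-trien-1-one | O=C=C(C[C@H](c1ccc(O[Si](C(C)C)(C(C)C)C(C)C)c2C=CC(C)(C)Oc12)CO[Si](C)(C)C(C)(C)C)C(O[Si](C(C)C)(C(C)C)C(C)C)=CC(=C)OCC=C | intermediate (not isolated)
25 | 2-[(2R)-3-(tert-butyldimethylsilyloxy)-2-[2,2-dimethyl-5-(triisopropylsilyloxy)-2H-chromen-8-yl]propyl]-5-(prop-2-enyloxy)-3-(triisopropylsilyloxy)cyclohexa-2,4-dien-1-one | O=C1CC(OCC=C)=CC(O[Si](C(C)C)(C(C)C)C(C)C)=C1C[C@H](c1ccc(O[Si](C(C)C)(C(C)C)C(C)C)c2C=CC(C)(C)Oc12)CO[Si](C)(C)C(C)(C)C | intermediate (not isolated)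
26 | 2-[(2R)-3-(tert-butyldimethylsilyloxy)-2-[2,2-dimethyl-5-(triisopropylsilyloxy)-2H-chromen-8-yl]propyl]-5-(prop-2-enyloxy)-3-(triisopropylsilyloxy)phenol | Oc1cc(OCC=C)cc(O[Si](C(C)C)(C(C)C)C(C)C)c1C[C@H](c1ccc(O[Si](C(C)C)(C(C)C)C(C)C)c2C=CC(C)(C)Oc12)CO[Si](C)(C)C(C)(C)C | intermediate
27 | tert-butyl{(2R)-2-[2,2-dimethyl-5-(triisopropylsilyloxy)-2H-chromen-8-yl]-3-[2-methoxy-4-(prop-2-enyloxy)-6-(triisopropylsilyloxy)phenyl]propoxy}dimethylsilane | COc1cc(OCC=C)cc(O[Si](C(C)C)(C(C)C)C(C)C)c1C[C@H](c1ccc(O[Si](C(C)C)(C(C)C)C(C)C)c2C=CC(C)(C)Oc12)CO[Si](C)(C)C(C)(C)C | intermediate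
28 | 8-[(2R)-1-hydroxy-3-[2-hydroxy-6-methoxy-4-(prop-2-enyloxy)phenyl]propan-2-yl]-2,2-dimethyl-2H-chromen-5-ol | COc1cc(OCC=C)cc(O)c1C[C@H](c1ccc(O)c2C=CC(C)(C)Oc12)CO | intermediate
29 | 8-[(3R)-5-methoxy-7-(prop-2-enyloxy)-3,4-dihydro-2H-chromen-3-yl]-2,2-dimethyl-2H-chromen-5-ol | COc1cc(OCC=C)cc2c1C[C@H](c1ccc(O)c3c1OC(C)(C)C=C3)CO2 | intermediate
30 | 8-[(3R)-7-hydroxy-5-methoxy-3,4-dihydro-2H-chromen-3-yl]-2,2-dimethyl-2H-chromen-5-ol (CNP0320659.1) | COc1cc(O)cc2c1C[C@H](c1ccc(O)c3c1OC(C)(C)C=C3)CO2 | target

## Step count and risk

Total step count: 14. Longest linear sequence: 13 steps (steps 1–8 from 1 to 19, then steps 10–14). Step 9 is a one-step side branch.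

**Step 10 (key step).** The cyclobutenone 21 is a donor-stabilised vinylogous ester, so ring opening to 22 may need temperatures at which side processes begin: acylation of the product phenol by 22, Claisen rearrangement of the allyl enol ether, or hydrolytic loss of the ynol ether. Stalling at the cycloadduct stage is also possible. The fallback sets out from 19 and 21 and separates the two halves of the cascade with a different mode of ketene generation. Compound 21 is irradiated (about 300 nm, room temperature) in the presence of 19, since cyclobutenones also open photochemically to vinylketenes. The cycloadduct 23 is isolated and then heated alone in toluene at 80 °C, so that 4π opening, 6π closure and tautomerisation take place in the absence of any ketene. The route is rejoined at 26.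

**Step 9.** Under acid the alcohol may cleave the strained ring (retro-Claisen-type opening), or adventitious water may hydrolyse the enol ether, and the exchange equilibrium may be unfavourable. The fallback sets out from 20: hydrolysis with dilute aqueous HCl gives cyclobutane-1,3-dione F1. Its acidic enol is then O-allylated with allyl alcohol under Mitsunobu conditions (PPh3, diisopropyl azodicarboxylate), which returns to the route at 21.

**Step 8.** Alpha-deprotonation of the ester may compete with addition of the carbenoid. Excess alkyllithium may metalate next to the aryl silyl ether during warming. The ynol ether may hydrolyse during purification. The fallback sets out from lactone 12: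
- reduction with i-Bu2AlH at −78 °C gives the lactol (4R)-4-[2,2-dimethyl-5-(triisopropylsilyloxy)-2H-chromen-8-yl]oxolan-2-ol F2;
- Ohira–Bestmann homologation (dimethyl (1-diazo-2-oxopropyl)phosphonate, K2CO3, MeOH) gives the alkynol (2R)-2-[2,2-dimethyl-5-(triisopropylsilyloxy)-2H-chromen-8-yl]pent-4-yn-1-ol F3;
- silylation (TBSCl, imidazole) gives the silyl ether tert-butyl{[(2R)-2-[2,2-dimethyl-5-(triisopropylsilyloxy)-2H-chromen-8-yl]pent-4-yn-1-yl]oxy}dimethylsilane F4;
- deprotonation with n-BuLi and oxidation of the lithium acetylide with lithium tert-butyl peroxide gives ynolate 18, which is silylated with TIPSCl as in step 8 to rejoin the route at 19.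

**Step 5.** Protodeboronation of the electron-rich, ortho-alkoxy boronic acid may outrun insertion of the rather unreactive five-membered lactone, and facial selectivity may be lower than with six-membered acceptors. The fallback sets out from 10. Suzuki–Miyaura coupling with 4-bromofuran-2(5H)-one (Pd(PPh3)4, K3PO4, dioxane/H2O) gives the butenolide 4-[2,2-dimethyl-5-(triisopropylsilyloxy)-2H-chromen-8-yl]furan-2(5H)-one F5. Copper hydride-catalysed asymmetric conjugate reduction (Cu(OAc)2, a chiral bisphosphine such as p-Tol-BINAP in the enantiomer that delivers the R centre, polymethylhydrosiloxane, t-BuOH, toluene) then sets the stereocentre by hydride delivery and returns to the route at 12.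

**Step 13.** With two acidic phenols competing for the alkoxyphosphonium ion, intermolecular etherification at the unhindered ring-B phenol and oligomerisation may erode the ring closure. The fallback sets out from 27 and installs the leaving group while both phenols are still silylated:
- selective cleavage of the primary TBS ether (pyridinium p-toluenesulfonate, MeOH, rt) gives the alcohol (2R)-2-[2,2-dimethyl-5-(triisopropylsilyloxy)-2H-chromen-8-yl]-3-[2-methoxy-4-(prop-2-enyloxy)-6-(triisopropylsilyloxy)phenyl]propan-1-ol F6;
- mesylation (MsCl, Et3N, CH2Cl2, 0 °C) gives its methanesulfonate F7;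
- CsF in DMF at high dilution removes both aryl silyl groups, and the ring-A phenoxide, generated next to the sulfonate, closes ring C by Williamson displacement (6-exo-tet), rejoining the route at 29.

## Further compounds

F0 | step 10 | none | none
F1 | step 9 | cyclobutane-1,3-dione | O=C1CC(=O)C1
F2 | step 8 | (4R)-4-[2,2-dimethyl-5-(triisopropylsilyloxy)-2H-chromen-8-yl]oxolan-2-ol (anomeric mixture) | OC1C[C@H](c2ccc(O[Si](C(C)C)(C(C)C)C(C)C)c3C=CC(C)(C)Oc23)CO1
F3 | step 8 | (2R)-2-[2,2-dimethyl-5-(triisopropylsilyloxy)-2H-chromen-8-yl]pent-4-yn-1-ol | C#CC[C@H](c1ccc(O[Si](C(C)C)(C(C)C)C(C)C)c2C=CC(C)(C)Oc12)CO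
F4 | step 8 | tert-butyl{[(2R)-2-[2,2-dimethyl-5-(triisopropylsilyloxy)-2H-chromen-8-yl]pent-4-yn-1-yl]oxy}dimethylsilane | C#CC[C@H](c1ccc(O[Si](C(C)C)(C(C)C)C(C)C)c2C=CC(C)(C)Oc12)CO[Si](C)(C)C(C)(C)C
F5 | step 5 | 4-[2,2-dimethyl-5-(triisopropylsilyloxy)-2H-chromen-8-yl]furan-2(5H)-one | O=C1C=C(c2ccc(O[Si](C(C)C)(C(C)C)C(C)C)c3C=CC(C)(C)Oc23)CO1
F6 | step 13 | (2R)-2-[2,2-dimethyl-5-(triisopropylsilyloxy)-2H-chromen-8-yl]-3-[2-methoxy-4-(prop-2-enyloxy)-6-(triisopropylsilyloxy)phenyl]propan-1-ol | COc1cc(OCC=C)cc(O[Si](C(C)C)(C(C)C)C(C)C)c1C[C@H](c1ccc(O[Si](C(C)C)(C(C)C)C(C)C)c2C=CC(C)(C)Oc12)CO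
F7 | step 13 | (2R)-2-[2,2-dimethyl-5-(triisopropylsilyloxy)-2H-chromen-8-yl]-3-[2-methoxy-4-(prop-2-enyloxy)-6-(triisopropylsilyloxy)phenyl]propyl methanesulfonate | COc1cc(OCC=C)cc(O[Si](C(C)C)(C(C)C)C(C)C)c1C[C@H](c1ccc(O[Si](C(C)C)(C(C)C)C(C)C)c2C=CC(C)(C)Oc12)COS(C)(=O)=O
A1 | alternative 1 | 3-methoxy-2-[(phenylsulfonyl)methyl]-5-(triisopropylsilyloxy)phenol | COc1cc(O[Si](C(C)C)(C(C)C)C(C)C)cc(O)c1CS(=O)(=O)c1ccccc1
A2 | alternative 1 | 2-[2,2-dimethyl-5-(triisopropylsilyloxy)-2H-chromen-8-yl]acetic acid | OC(=O)Cc1ccc(O[Si](C(C)C)(C(C)C)C(C)C)c2C=CC(C)(C)Oc12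
A3 | alternative 1 | (3R)-3-[2,2-dimethyl-5-(triisopropylsilyloxy)-2H-chromen-8-yl]-5-methoxy-7-(triisopropylsilyloxy)-3,4-dihydro-2H-chromen-2-one | COc1cc(O[Si](C(C)C)(C(C)C)C(C)C)cc2c1C[C@H](c1ccc(O[Si](C(C)C)(C(C)C)C(C)C)c3C=CC(C)(C)Oc13)C(=O)O2
A4 | alternative 2 | 2-methoxy-4-(triisopropylsilyloxy)-6-(trimethylsilyl)phenyl trifluoromethanesulfonate | COc1cc(O[Si](C(C)C)(C(C)C)C(C)C)cc([Si](C)(C)C)c1OS(=O)(=O)C(F)(F)F
A5 | alternative 2 | (2R)-3-chloro-2-[2,2-dimethyl-5-(triisopropylsilyloxy)-2H-chromen-8-yl]propan-1-ol | ClC[C@H](c1ccc(O[Si](C(C)C)(C(C)C)C(C)C)c2C=CC(C)(C)Oc12)CO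
A6 | alternative 2 | {[(3R)-3-[2,2-dimethyl-5-(triisopropylsilyloxy)-2H-chromen-8-yl]-5-methoxy-3,4-dihydro-2H-chromen-7-yl]oxy}triisopropylsilane | COc1cc(O[Si](C(C)C)(C(C)C)C(C)C)cc2c1C[C@H](c1ccc(O[Si](C(C)C)(C(C)C)C(C)C)c3C=CC(C)(C)Oc13)CO2
A7 | alternative 3 | 2-methoxy-6-(methoxymethoxy)-4-(triisopropylsilyloxy)phenyl trifluoromethanesulfonate | COCOc1cc(O[Si](C(C)C)(C(C)C)C(C)C)cc(OC)c1OS(=O)(=O)C(F)(F)F
A8 | alternative 3 | 2-ethenyl-4,4,5,5-tetramethyl-1,3,2-dioxaborolane | C=CB1OC(C)(C)C(C)(C)O1
A9 | alternative 3 | 2-[(1R)-1-[2,2-dimethyl-5-(triisopropylsilyloxy)-2H-chromen-8-yl]-2-[2-methoxy-6-(methoxymethoxy)-4-(triisopropylsilyloxy)phenyl]ethyl]-4,4,5,5-tetramethyl-1,3,2-dioxaborolane | COc1cc(O[Si](C(C)C)(C(C)C)C(C)C)cc(OCOC)c1C[C@H](c1ccc(O[Si](C(C)C)(C(C)C)C(C)C)c2C=CC(C)(C)Oc12)B1OC(C)(C)C(C)(C)O1
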